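## The problem

The target 23 is a linear tridepside: three benzoate rings joined head to tail by two aryl ester bonds. Ring A (2,4-dihydroxy-3,6-dimethylbenzoyl) acylates the C4 oxygen of ring B (2-methoxy-3,5,6-trimethylbenzoyl), and ring B acylates the C4 oxygen of ring C (2-methoxy-3,6-dimethylbenzoic acid, free carboxyl). There is no stereocentre and no ring beyond the three arenes, so nothing has to be controlled in space. The task is one of substitution pattern, hindered bond formation and the order of protecting-group removal.

Both ester carbonyls carry two ortho substituents and the ring B oxygen sits between two methyl groups. The A–B ester therefore joins a di-ortho-substituted acid to a di-ortho-substituted phenol. Once made, the aryl esters will not survive hydroxide or alkoxide, so every saponification must come before them and the closing steps must be neutral or acidic. Three sets of groups have to be released at different times: the ring B phenol, the ring C carboxyl and the ring A phenols.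

Rings A and C map onto a commercial 3-methylorsellinate; ring B, fully substituted, does not. Ring B is an orsellinate (C1 carboxyl, C2 and C4 oxygens, C6 methyl) whose two remaining carbons, C3 and C5, both bear methyl. These are exactly the positions that the two oxygens activate toward electrophiles. Exhaustive bromination therefore places a halogen on each without any choice of site, and both halogens can be exchanged for methyl in one cross-coupling operation.

## Retrosynthesis

**Unmasking (23 from 22 from 21).** The last bonds cut are the two O–benzyl bonds on ring A (23 back to acid 22) and the O–tert-butyl bond on ring C (22 back to the fully protected tridepside 21). A benzyl ether on the ring B oxygen, a tert-butyl ester on ring C and benzyl ethers on ring A give the three-way differentiation the chain needs. The acid step is placed before the hydrogenolysis so that the tert-butyl cation never meets the free resorcinol of ring A, and the route ends under neutral conditions.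

**A–B ester (21 from 17 and 19).** The acyl C–O bond between rings A and B is cut to the B–C phenol 17 and the ring A acid 19, activated as chloride 20. Making this bond last is preferred over making it first. An A–B fragment would need a ring B carboxyl that can be released beside an aryl ester, and the methyl ester of the key-step product cannot. The forward reaction must join two doubly flanked partners, so an anionic phenoxide and an aroyl chloride are used.

**B–C ester (17 from 16, from 8 and 14).** Phenol 17 comes from benzyl ether 16 by hydrogenolysis. Cutting the B–C acyl C–O bond of 16 gives the ring B acid 8 (as chloride 15) and the ring C phenol 14. Both pieces are single arenes. The phenol of 14 has only one ortho methyl, so this union is the easier of the two.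

**Ring B (8 from 7, from 5 and 6).** Acid 8 is the saponification product of methyl ester 7, done while no aryl ester is present. In 7 the C3–CH3 and C5–CH3 bonds are cut together, leading to dibromide 5 and trimethylboroxine 6. This cut is preferred over building the ring from acyclic pieces because the oxygen and carboxyl pattern is then bought, not made, and the only new bonds are two aryl–methyl bonds of a well-known kind. A neighbouring cut that buys the C3 methyl with 9 and couples only at C5 is equally short and is held in reserve. The twofold version is kept as first choice because it installs both methyls in one operation from the simpler orsellinate 1 and leaves a dibromide from which both positions could be varied. The forward reaction must couple two hindered bromides without reduction.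

**Dibromide (5 from 4, from 2, from 1 and 3).** The 2-O-methyl bond of 5 is cut to phenol 4, the 4-O-benzyl bond of 4 to diol 2 and benzyl bromide 3, and the two C–Br bonds of 2 to methyl orsellinate 1. Bromination comes first because a free resorcinol accepts bromine even at C3 between the two oxygens, whereas a diether resists substitution there. The two hydroxyls of 2 are then told apart by acidity and chelation.

**Ring C (14 from 13, 12, 11, 10 and 9).** Phenol 14 arises from benzyl ether 13 by hydrogenolysis, 13 from acid 12 by O-alkylative tert-butylation, 12 from methyl ester 11 by saponification, 11 from phenol 10 by methylation and 10 from commercial 9 and 3 by benzylation of the unchelated hydroxyl. The ester exchange is unavoidable: a methyl ester could not be removed at the end, and a benzyl ester would fall with the ring B benzyl ether.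

**Ring A (19 from 18, from 9 and 3).** Acid 19 is the saponification product of bis-benzyl ether 18, which comes from 9 and 3 in one exhaustive benzylation.

## Roads not taken

**Alternative 1:** Ring B is cut across C5–C6 and C2–C3 into pentan-3-one A1 and diethyl ethylidenemalonate A2.

- Forward step: the enolate of A1 adds to A2 and the second α-carbon of the ketone then acylates one malonate ester. This gives ethyl 3,5,6-trimethyl-2,4-dioxocyclohexane-1-carboxylate A3 as a mixture of tautomers and diastereomers. Dehydrogenation would give ethyl 2,4-dihydroxy-3,5,6-trimethylbenzoate A4, and benzylation and methylation as in steps 2 and 3 would lead to the ethyl ester analogue of 7.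
- Merits: all three ring methyls come from bulk chemicals, no palladium or bromine is needed, and the labile centres of A3 vanish on aromatization. The count to a protected ring B ester is the same four steps.
- Weak points: the polarity is the unfavourable one. A simple ketone enolate must be generated beside an acceptor that is itself readily deprotonated at its γ-position and prone to oligomerize, and the adduct is more acidic than the donor. The oxidation of a fully substituted dione with three methyl groups is the step where dihydro-orsellinate routes usually lose material, through halogenation at the wrong carbon or over-oxidation.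
- Comparison: this road is better in cost and atom economy and equal in length. The chosen plan sets against it that bromination of a resorcinol and methyl cross-coupling are both routine on this substrate class, and that the oxygenation pattern of 1 is already correct.

**Alternative 2:** Ring B is cut into a vinylketene and an alkyne while already attached to ring C.

- Forward step: irradiation of benzyl 4-{[(4E)-2-diazo-4-methyl-3-oxohex-4-enoyl]oxy}-2-methoxy-3,6-dimethylbenzoate A5 triggers a Wolff shift. The vinylketene adds 1-methoxypropyne A6 by [2+2] cycloaddition, and four-electron ring opening followed by six-electron electrocyclization gives the B–C phenol benzyl 4-[(4-hydroxy-2-methoxy-3,5,6-trimethylbenzoyl)oxy]-2-methoxy-3,6-dimethylbenzoate A7.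
- Merits: the road is convergent. The B–C ester is made at an unhindered acyclic stage, the C2 methoxy arrives with the alkyne in the correct orientation, and the C4 hydroxyl is born free. A7 would be reached in fewer operations than the seven (steps 1 to 5, 11 and 12) that lead to 17, with no hindered saponification or esterification.
- Weak points: 2-diazo-1,3-dicarbonyl compounds rearrange less cleanly than simple diazo ketones. The aryl ester chromophore can itself react under irradiation. A hexasubstituted arene requires electrocyclization of a very crowded dienylketene. A6 is a volatile ynol ether that must be prepared.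
- Comparison: in step economy and convergence this road is better. The chosen plan sets against it that no step depends on a photochemical cascade at its steric limit, and that its failure modes are ordinary and have ordinary remedies.

**Alternative 3:** Ring A is cut at its C1–C6 bond together with the A–B ester C–O bond.

- Forward step: heating 6-(3,5-dioxohexan-2-yl)-2,2-dimethyl-4H-1,3-dioxin-4-one A8 with phenol A7 releases an acylketene that the phenol captures. The resulting trioxooctanoate A9 cyclizes by aldol condensation and dehydration to the benzyl ester of the target, A10, which hydrogenolysis would convert into 23.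
- Merits: the doubly hindered A–B ester is formed by addition of the phenol to an unhindered ketene, which is arguably a better answer to that bond than step 15. Ring A needs no protecting groups and the end is a single hydrogenolysis.
- Weak points: A8 takes several steps to make. A9 is an activated aryl ester carrying an enolizable 5-oxo group, so lactonization to a 4-hydroxypyranone with loss of the phenol competes with the aldol closure. The base needed for aromatization threatens the B–C ester. The road also leaves ring B unsolved, so it replaces steps 13 to 17, not the key step.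
- Comparison: the chosen plan sets against it that ring A is commercial as 9 and reaches 19 in two steps, and that no polyketone has to be handled.

Key step: step 4

Remark on the chemistry: 23 has no stereocentre and no double-bond isomerism, so all structures are written without stereodescriptors. Compounds 1, 3, 6 and 9 are taken as commercial.

## Route

Step 1
Reactants: 1 methyl orsellinate (methyl 2,4-dihydroxy-6-methylbenzoate)
Product: 2 methyl 3,5-dibromo-2,4-dihydroxy-6-methylbenzoate
Conditions: NBS (2.1 equiv), MeCN, 0 °C → rt
Reagents that add atoms: N-bromosuccinimide, O=C1CCC(=O)N1Br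
Why: Electrophilic aromatic bromination; C3 and C5 are the only free ring positions and both are ortho or para to the two hydroxyls, so two equivalents give the dibromide with no regiochemical choice, and the free phenol allows substitution even at C3 between the oxygens.

Step 2
Reactants: 2 methyl 3,5-dibromo-2,4-dihydroxy-6-methylbenzoate; 3 benzyl bromide
Product: 4 methyl 4-(benzyloxy)-3,5-dibromo-2-hydroxy-6-methylbenzoate
Conditions: 3 (1.05 equiv), KHCO3 (1.5 equiv), DMF, 40 °C
Reagents that add atoms: benzyl bromide (3), BrCc1ccccc1
Why: Williamson etherification; the 4-hydroxyl, flanked by two bromines and para to the ester, is acidic enough for hydrogencarbonate, while the 2-hydroxyl is held in a hydrogen bond to the ester carbonyl, so one equivalent of 3 should alkylate O4 only.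

Step 3
Reactants: 4 methyl 4-(benzyloxy)-3,5-dibromo-2-hydroxy-6-methylbenzoate
Product: 5 methyl 4-(benzyloxy)-3,5-dibromo-2-methoxy-6-methylbenzoate
Conditions: MeI (3 equiv), K2CO3, DMF, 50 °C
Reagents that add atoms: iodomethane, CI
Why: Williamson methylation of the chelated salicylate hydroxyl, which needs the stronger base, excess alkylating agent and warming but is standard for 2-hydroxybenzoates.

Step 4
Reactants: 5 methyl 4-(benzyloxy)-3,5-dibromo-2-methoxy-6-methylbenzoate; 6 trimethylboroxine
Product: 7 methyl 4-(benzyloxy)-2-methoxy-3,5,6-trimethylbenzoate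
Conditions: 6 (2 equiv), Pd(OAc)2 (5 mol%), SPhos (2-dicyclohexylphosphino-2',6'-dimethoxybiphenyl, 10 mol%), K3PO4 (6 equiv), toluene/H2O (10:1), 100 °C
Reagents that add atoms: trimethylboroxine (6), CB1OB(C)OB(C)O1
Why: Twofold Suzuki–Miyaura methylation, the closest known reaction type being the methylation of di-ortho-substituted aryl bromides with trimethylboroxine or methylboronic acid under Pd(OAc)2 and a dialkylbiarylphosphine. Pd(OAc)2 is reduced in the flask to a zerovalent palladium–SPhos complex that inserts into a C–Br bond; aqueous K3PO4 opens the boroxine to a methylboronate that passes its methyl to the arylpalladium bromide, and C–C reductive elimination releases the arene and the zerovalent catalyst, the cycle then running again at the other bromide. No ring is closed and no stereocentre is formed. Site selectivity is not needed because both C3 and C5 are to be methylated; what is needed is chemoselectivity for coupling over hydrodebromination, over palladium-mediated C–H arylation of the benzyl ring and over ester hydrolysis. The bulky, electron-rich monophosphine speeds oxidative addition into the electron-rich, doubly flanked C–Br bonds as well as reductive elimination, and the excess of 6 keeps transmetalation ahead of the side paths; methyl has no β-hydrogen, so β-hydride elimination cannot intervene. The methyl ester is shielded by its two ortho substituents and should survive hot aqueous phosphate, and the benzyl ether is inert.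

Step 5
Reactants: 7 methyl 4-(benzyloxy)-2-methoxy-3,5,6-trimethylbenzoate
Product: 8 4-(benzyloxy)-2-methoxy-3,5,6-trimethylbenzoic acid
Conditions: KOH, DMSO/H2O (4:1), 100 °C; then aq. HCl
Reagents that add atoms: potassium hydroxide, [K+].[OH-] (oxygen of the carboxyl OH)
Why: Saponification of a di-ortho-substituted methyl benzoate, which needs poorly solvated hydroxide in hot aqueous DMSO; the benzyl and methyl ethers are inert to base, and no aryl ester is yet present.

Step 6
Reactants: 9 methyl 2,4-dihydroxy-3,6-dimethylbenzoate; 3 benzyl bromide
Product: 10 methyl 4-(benzyloxy)-2-hydroxy-3,6-dimethylbenzoate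
Conditions: 3 (1.05 equiv), K2CO3, acetone, reflux
Reagents that add atoms: benzyl bromide (3), BrCc1ccccc1
Why: Williamson etherification; in orsellinate esters the 4-hydroxyl reacts first because the 2-hydroxyl is chelated to the ester carbonyl.

Step 7
Reactants: 10 methyl 4-(benzyloxy)-2-hydroxy-3,6-dimethylbenzoate
Product: 11 methyl 4-(benzyloxy)-2-methoxy-3,6-dimethylbenzoate
Conditions: MeI, K2CO3, DMF, 60 °C
Reagents that add atoms: iodomethane, CI
Why: Williamson methylation of the remaining chelated hydroxyl under forcing conditions, as in step 3.

Step 8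
Reactants: 11 methyl 4-(benzyloxy)-2-methoxy-3,6-dimethylbenzoate
Product: 12 4-(benzyloxy)-2-methoxy-3,6-dimethylbenzoic acid
Conditions: KOH, DMSO/H2O (4:1), 100 °C; then aq. HCl
Reagents that add atoms: potassium hydroxide, [K+].[OH-] (oxygen of the carboxyl OH)
Why: Saponification of a hindered methyl benzoate as in step 5; the ethers are untouched.

Step 9
Reactants: 12 4-(benzyloxy)-2-methoxy-3,6-dimethylbenzoic acid
Product: 13 tert-butyl 4-(benzyloxy)-2-methoxy-3,6-dimethylbenzoate
Conditions: Me2NCH(OtBu)2 (4 equiv), toluene, 85 °C
Reagents that add atoms: N,N-dimethylformamide di-tert-butyl acetal, CN(C)C(OC(C)(C)C)OC(C)(C)C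
Why: O-Alkylative esterification; the carboxylate oxygen is tert-butylated by the protonated amide acetal, so crowding at the carbonyl carbon does not matter.

Step 10
Reactants: 13 tert-butyl 4-(benzyloxy)-2-methoxy-3,6-dimethylbenzoate
Product: 14 tert-butyl 4-hydroxy-2-methoxy-3,6-dimethylbenzoate
Conditions: H2 (1 atm), Pd/C, EtOAc, rt
Reagents that add atoms: none
Why: Hydrogenolysis of an aryl benzyl ether; the tert-butyl ester and methyl ether are inert.

Step 11
Reactants: 8 4-(benzyloxy)-2-methoxy-3,5,6-trimethylbenzoic acid; 14 tert-butyl 4-hydroxy-2-methoxy-3,6-dimethylbenzoate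
Product: 16 tert-butyl 4-{[4-(benzyloxy)-2-methoxy-3,5,6-trimethylbenzoyl]oxy}-2-methoxy-3,6-dimethylbenzoate, via 4-(benzyloxy)-2-methoxy-3,5,6-trimethylbenzoyl chloride 15 (not isolated)
Conditions: (COCl)2, DMF (cat.), CH2Cl2, 0 °C → rt; evaporate; then 14, NaH, THF, 0 °C → rt
Reagents that add atoms: oxalyl chloride, O=C(Cl)C(Cl)=O (chlorine of intermediate 15 only; nothing from it remains in 16)
Why: Acid chloride formation through the chloroiminium salt from DMF, then acylation of a sodium phenoxide; the phenol of 14 has only one ortho methyl, the electron-rich 2,6-disubstituted aroyl chloride ionizes readily toward the anionic nucleophile, and the tert-butyl ester survives these non-acidic conditions.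

Step 12
Reactants: 16 tert-butyl 4-{[4-(benzyloxy)-2-methoxy-3,5,6-trimethylbenzoyl]oxy}-2-methoxy-3,6-dimethylbenzoate
Product: 17 tert-butyl 4-[(4-hydroxy-2-methoxy-3,5,6-trimethylbenzoyl)oxy]-2-methoxy-3,6-dimethylbenzoate
Conditions: H2 (1 atm), Pd/C, EtOAc, rt
Reagents that add atoms: none
Why: Hydrogenolysis of the ring B benzyl ether under neutral conditions; the aryl ester and the tert-butyl ester are not reduced.

Step 13
Reactants: 9 methyl 2,4-dihydroxy-3,6-dimethylbenzoate; 3 benzyl bromide
Product: 18 methyl 2,4-bis(benzyloxy)-3,6-dimethylbenzoate
Conditions: 3 (2.5 equiv), K2CO3 (3 equiv), DMF, 70 °C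
Reagents that add atoms: benzyl bromide (3), BrCc1ccccc1
Why: Exhaustive Williamson etherification; excess 3 and heat in DMF alkylate the chelated 2-hydroxyl as well as the 4-hydroxyl.

Step 14
Reactants: 18 methyl 2,4-bis(benzyloxy)-3,6-dimethylbenzoate
Product: 19 2,4-bis(benzyloxy)-3,6-dimethylbenzoic acid
Conditions: KOH, DMSO/H2O (4:1), 100 °C; then aq. HCl
Reagents that add atoms: potassium hydroxide, [K+].[OH-] (oxygen of the carboxyl OH)
Why: Saponification of a hindered methyl benzoate as in step 5; benzyl ethers are stable to hydroxide.

Step 15
Reactants: 19 2,4-bis(benzyloxy)-3,6-dimethylbenzoic acid; 17 tert-butyl 4-[(4-hydroxy-2-methoxy-3,5,6-trimethylbenzoyl)oxy]-2-methoxy-3,6-dimethylbenzoate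
Product: 21 tert-butyl 4-{[4-{[2,4-bis(benzyloxy)-3,6-dimethylbenzoyl]oxy}-2-methoxy-3,5,6-trimethylbenzoyl]oxy}-2-methoxy-3,6-dimethylbenzoate, via 2,4-bis(benzyloxy)-3,6-dimethylbenzoyl chloride 20 (not isolated)
Conditions: (COCl)2, DMF (cat.), CH2Cl2, 0 °C → rt; evaporate; then 17, NaH, THF, 0 → 60 °C
Reagents that add atoms: oxalyl chloride, O=C(Cl)C(Cl)=O (chlorine of intermediate 20 only; nothing from it remains in 21)
Why: Acylation of a 2,6-dimethylphenoxide by a 2,6-disubstituted aroyl chloride, the reaction type by which hindered aryl mesitoates are made; the naked phenoxide oxygen and mild heating should overcome the shielding, and the existing B–C ester, itself doubly flanked, should resist the phenoxide.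

Step 16
Reactants: 21 tert-butyl 4-{[4-{[2,4-bis(benzyloxy)-3,6-dimethylbenzoyl]oxy}-2-methoxy-3,5,6-trimethylbenzoyl]oxy}-2-methoxy-3,6-dimethylbenzoate
Product: 22 4-{[4-{[2,4-bis(benzyloxy)-3,6-dimethylbenzoyl]oxy}-2-methoxy-3,5,6-trimethylbenzoyl]oxy}-2-methoxy-3,6-dimethylbenzoic acid
Conditions: TFA/CH2Cl2 (1:4), 0 °C → rt
Reagents that add atoms: none
Why: Acidolysis of the tert-butyl ester with loss of 2-methylpropene; the aryl esters and methyl ethers are stable to the acid, ring A is still protected and so is not alkylated by the cation, and any partial loss of a benzyl group would be made good in step 17.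

Step 17
Reactants: 22 4-{[4-{[2,4-bis(benzyloxy)-3,6-dimethylbenzoyl]oxy}-2-methoxy-3,5,6-trimethylbenzoyl]oxy}-2-methoxy-3,6-dimethylbenzoic acid
Product: 23 4-{[4-[(2,4-dihydroxy-3,6-dimethylbenzoyl)oxy]-2-methoxy-3,5,6-trimethylbenzoyl]oxy}-2-methoxy-3,6-dimethylbenzoic acid (CNP0425440.0)
Conditions: H2 (1 atm), Pd/C, EtOAc, rt
Reagents that add atoms: none
Why: Hydrogenolysis of the two aryl benzyl ethers under neutral conditions, the classical last step of depside synthesis; both ester links and the free acid are untouched and toluene is the only by-product.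

## Compound list

1 | methyl orsellinate (methyl 2,4-dihydroxy-6-methylbenzoate) | COC(=O)c1c(C)cc(O)cc1O | starting material
2 | methyl 3,5-dibromo-2,4-dihydroxy-6-methylbenzoate | COC(=O)c1c(C)c(Br)c(O)c(Br)c1O | intermediate
3 | benzyl bromide | BrCc1ccccc1 | starting material
4 | methyl 4-(benzyloxy)-3,5-dibromo-2-hydroxy-6-methylbenzoate | COC(=O)c1c(C)c(Br)c(OCc2ccccc2)c(Br)c1O | intermediate
5 | methyl 4-(benzyloxy)-3,5-dibromo-2-methoxy-6-methylbenzoate | COC(=O)c1c(C)c(Br)c(OCc2ccccc2)c(Br)c1OC | intermediate
6 | trimethylboroxine | CB1OB(C)OB(C)O1 | starting material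
7 | methyl 4-(benzyloxy)-2-methoxy-3,5,6-trimethylbenzoate | COC(=O)c1c(C)c(C)c(OCc2ccccc2)c(C)c1OC | intermediate
8 | 4-(benzyloxy)-2-methoxy-3,5,6-trimethylbenzoic acid | OC(=O)c1c(C)c(C)c(OCc2ccccc2)c(C)c1OC | intermediate
9 | methyl 2,4-dihydroxy-3,6-dimethylbenzoate | COC(=O)c1c(C)cc(O)c(C)c1O | starting material
10 | methyl 4-(benzyloxy)-2-hydroxy-3,6-dimethylbenzoate | COC(=O)c1c(C)cc(OCc2ccccc2)c(C)c1O | intermediate
11 | methyl 4-(benzyloxy)-2-methoxy-3,6-dimethylbenzoate | COC(=O)c1c(C)cc(OCc2ccccc2)c(C)c1OC | intermediate
12 | 4-(benzyloxy)-2-methoxy-3,6-dimethylbenzoic acid | OC(=O)c1c(C)cc(OCc2ccccc2)c(C)c1OC | intermediate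
13 | tert-butyl 4-(benzyloxy)-2-methoxy-3,6-dimethylbenzoate | CC(C)(C)OC(=O)c1c(C)cc(OCc2ccccc2)c(C)c1OC | intermediate
14 | tert-butyl 4-hydroxy-2-methoxy-3,6-dimethylbenzoate | CC(C)(C)OC(=O)c1c(C)cc(O)c(C)c1OC | intermediate
15 | 4-(benzyloxy)-2-methoxy-3,5,6-trimethylbenzoyl chloride | ClC(=O)c1c(C)c(C)c(OCc2ccccc2)c(C)c1OC | intermediate
16 | tert-butyl 4-{[4-(benzyloxy)-2-methoxy-3,5,6-trimethylbenzoyl]oxy}-2-methoxy-3,6-dimethylbenzoate | COc1c(C)c(OC(=O)c2c(C)c(C)c(OCc3ccccc3)c(C)c2OC)cc(C)c1C(=O)OC(C)(C)C | intermediate
17 | tert-butyl 4-[(4-hydroxy-2-methoxy-3,5,6-trimethylbenzoyl)oxy]-2-methoxy-3,6-dimethylbenzoate | COc1c(C)c(OC(=O)c2c(C)c(C)c(O)c(C)c2OC)cc(C)c1C(=O)OC(C)(C)C | intermediate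
18 | methyl 2,4-bis(benzyloxy)-3,6-dimethylbenzoate | COC(=O)c1c(C)cc(OCc2ccccc2)c(C)c1OCc1ccccc1 | intermediate
19 | 2,4-bis(benzyloxy)-3,6-dimethylbenzoic acid | OC(=O)c1c(C)cc(OCc2ccccc2)c(C)c1OCc1ccccc1 | intermediate
20 | 2,4-bis(benzyloxy)-3,6-dimethylbenzoyl chloride | ClC(=O)c1c(C)cc(OCc2ccccc2)c(C)c1OCc1ccccc1 | intermediate
21 | tert-butyl 4-{[4-{[2,4-bis(benzyloxy)-3,6-dimethylbenzoyl]oxy}-2-methoxy-3,5,6-trimethylbenzoyl]oxy}-2-methoxy-3,6-dimethylbenzoate | COc1c(C)c(OC(=O)c2c(C)c(C)c(OC(=O)c3c(C)cc(OCc4ccccc4)c(C)c3OCc5ccccc5)c(C)c2OC)cc(C)c1C(=O)OC(C)(C)C | intermediate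
22 | 4-{[4-{[2,4-bis(benzyloxy)-3,6-dimethylbenzoyl]oxy}-2-methoxy-3,5,6-trimethylbenzoyl]oxy}-2-methoxy-3,6-dimethylbenzoic acid | COc1c(C)c(OC(=O)c2c(C)c(C)c(OC(=O)c3c(C)cc(OCc4ccccc4)c(C)c3OCc5ccccc5)c(C)c2OC)cc(C)c1C(=O)O | intermediate
23 | 4-{[4-[(2,4-dihydroxy-3,6-dimethylbenzoyl)oxy]-2-methoxy-3,5,6-trimethylbenzoyl]oxy}-2-methoxy-3,6-dimethylbenzoic acid (CNP0425440.0) | COc1c(C)c(OC(=O)c2c(C)c(C)c(OC(=O)c3c(C)cc(O)c(C)c3O)c(C)c2OC)cc(C)c1C(=O)O | target

## Step count and risks

Total: 17 steps. Longest linear sequence: 10 steps (1, 2, 3, 4, 5, 11, 12, 15, 16, 17). The ring C branch (6 to 10, then 11, 12, 15, 16, 17) is equally long, and the ring A branch adds two steps (13, 14) before it joins at step 15.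

**Step 4 (key step).** The most likely failures are incomplete coupling at the second bromide and hydrodebromination. After the first methyl is in place the ring is more electron-rich, so oxidative addition is slower, and methyl transfer from boron is slow; the C3 bromide between two alkoxy groups is the harder site. A second failure is ring closure of the arylpalladium bromide onto an ortho C–H of the neighbouring benzyl group. The fallback sets out from 9, which already carries the C3 methyl, and returns to the route at 7:
- One equivalent of N-bromosuccinimide at the single free ring position should give methyl 5-bromo-2,4-dihydroxy-3,6-dimethylbenzoate F1.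
- Benzylation of the unchelated hydroxyl with 3 and K2CO3 gives methyl 4-(benzyloxy)-5-bromo-2-hydroxy-3,6-dimethylbenzoate F2.
- Methylation with iodomethane and K2CO3 gives methyl 4-(benzyloxy)-5-bromo-2-methoxy-3,6-dimethylbenzoate F3.
- A single methyl coupling of F3 with 6 then forms 7.

Only one aryl–methyl bond is made by coupling, at the less hindered site, and the step count is unchanged.

**Step 15.** Acyl transfer may stall because both partners are shielded on both sides. A slow reaction would let the phenoxide scramble the existing B–C ester, or the chloride hydrolyse back to 19 on work-up. The fallback sets out from 17 and returns at 23. It moves this union to acylium-type activation on a substrate without acid-labile groups: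
- Acidolysis of 17 with TFA gives 4-[(4-hydroxy-2-methoxy-3,5,6-trimethylbenzoyl)oxy]-2-methoxy-3,6-dimethylbenzoic acid F4.
- Selective carboxylate alkylation with 3 and KHCO3 in DMF gives benzyl 4-[(4-hydroxy-2-methoxy-3,5,6-trimethylbenzoyl)oxy]-2-methoxy-3,6-dimethylbenzoate F5 (the same compound as A7).
- Condensation of F5 with 19 by trifluoroacetic anhydride in toluene, the classical method for hindered aryl esters, gives benzyl 4-{[4-{[2,4-bis(benzyloxy)-3,6-dimethylbenzoyl]oxy}-2-methoxy-3,5,6-trimethylbenzoyl]oxy}-2-methoxy-3,6-dimethylbenzoate F6.
- One hydrogenolysis over Pd/C removes all three benzyl groups and gives 23.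

**Step 2.** Benzylation may lose its site selectivity or run on to the dibenzyl ether, because both hydroxyls of 2 are acidified by ortho bromine and the O4 anion is the more crowded one. The fallback sets out from 1 and returns at 4: benzylation of 1 with 3 and K2CO3 in acetone, whose selectivity for the unchelated hydroxyl is well established, gives methyl 4-(benzyloxy)-2-hydroxy-6-methylbenzoate F7. Two equivalents of N-bromosuccinimide then brominate para and ortho to the free 2-hydroxyl and give 4.

**Step 5.** Hydrolysis of the ester between a methoxy and a methyl group may be incomplete, or forcing it may start nucleophilic loss of the 2-O-methyl group. The fallback sets out from 7 and returns at 8 by a redox detour that does not depend on attack of hydroxide at the shielded carbonyl: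
- Reduction with LiAlH4 in THF gives [4-(benzyloxy)-2-methoxy-3,5,6-trimethylphenyl]methanol F8.
- Oxidation with MnO2 gives 4-(benzyloxy)-2-methoxy-3,5,6-trimethylbenzaldehyde F9.
- Pinnick oxidation (NaClO2, NaH2PO4, 2-methylbut-2-ene) gives 8.

## Further compounds

F1 | step 4 | methyl 5-bromo-2,4-dihydroxy-3,6-dimethylbenzoate | COC(=O)c1c(C)c(Br)c(O)c(C)c1O
F2 | step 4 | methyl 4-(benzyloxy)-5-bromo-2-hydroxy-3,6-dimethylbenzoate | COC(=O)c1c(C)c(Br)c(OCc2ccccc2)c(C)c1O
F3 | step 4 | methyl 4-(benzyloxy)-5-bromo-2-methoxy-3,6-dimethylbenzoate | COC(=O)c1c(C)c(Br)c(OCc2ccccc2)c(C)c1OC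
F4 | step 15 | 4-[(4-hydroxy-2-methoxy-3,5,6-trimethylbenzoyl)oxy]-2-methoxy-3,6-dimethylbenzoic acid | COc1c(C)c(OC(=O)c2c(C)c(C)c(O)c(C)c2OC)cc(C)c1C(=O)O
F5 | step 15 | benzyl 4-[(4-hydroxy-2-methoxy-3,5,6-trimethylbenzoyl)oxy]-2-methoxy-3,6-dimethylbenzoate | COc1c(C)c(OC(=O)c2c(C)c(C)c(O)c(C)c2OC)cc(C)c1C(=O)OCc1ccccc1
F6 | step 15 | benzyl 4-{[4-{[2,4-bis(benzyloxy)-3,6-dimethylbenzoyl]oxy}-2-methoxy-3,5,6-trimethylbenzoyl]oxy}-2-methoxy-3,6-dimethylbenzoate | COc1c(C)c(OC(=O)c2c(C)c(C)c(OC(=O)c3c(C)cc(OCc4ccccc4)c(C)c3OCc5ccccc5)c(C)c2OC)cc(C)c1C(=O)OCc1ccccc1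
F7 | step 2 | methyl 4-(benzyloxy)-2-hydroxy-6-methylbenzoate | COC(=O)c1c(C)cc(OCc2ccccc2)cc1O
F8 | step 5 | [4-(benzyloxy)-2-methoxy-3,5,6-trimethylphenyl]methanol | OCc1c(C)c(C)c(OCc2ccccc2)c(C)c1OC
F9 | step 5 | 4-(benzyloxy)-2-methoxy-3,5,6-trimethylbenzaldehyde | O=Cc1c(C)c(C)c(OCc2ccccc2)c(C)c1OC
A1 | alternative 1 | pentan-3-one | CCC(=O)CC
A2 | alternative 1 | diethyl ethylidenemalonate | CCOC(=O)C(=CC)C(=O)OCC
A3 | alternative 1 | ethyl 3,5,6-trimethyl-2,4-dioxocyclohexane-1-carboxylate | CCOC(=O)C1C(C)C(C)C(=O)C(C)C1=O
A4 | alternative 1 | ethyl 2,4-dihydroxy-3,5,6-trimethylbenzoate | CCOC(=O)c1c(C)c(C)c(O)c(C)c1O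
A5 | alternative 2 | benzyl 4-{[(4E)-2-diazo-4-methyl-3-oxohex-4-enoyl]oxy}-2-methoxy-3,6-dimethylbenzoate | COc1c(C)c(OC(=O)C(=[N+]=[N-])C(=O)/C(C)=C/C)cc(C)c1C(=O)OCc1ccccc1
A6 | alternative 2 | 1-methoxypropyne | COC#CC
A7 | alternative 2 | benzyl 4-[(4-hydroxy-2-methoxy-3,5,6-trimethylbenzoyl)oxy]-2-methoxy-3,6-dimethylbenzoate | COc1c(C)c(OC(=O)c2c(C)c(C)c(O)c(C)c2OC)cc(C)c1C(=O)OCc1ccccc1
A8 | alternative 3 | 6-(3,5-dioxohexan-2-yl)-2,2-dimethyl-4H-1,3-dioxin-4-one | CC(=O)CC(=O)C(C)C1=CC(=O)OC(C)(C)O1
A9 | alternative 3 | benzyl 4-({2-methoxy-3,5,6-trimethyl-4-[(4-methyl-3,5,7-trioxooctanoyl)oxy]benzoyl}oxy)-2-methoxy-3,6-dimethylbenzoate | COc1c(C)c(OC(=O)c2c(C)c(C)c(OC(=O)CC(=O)C(C)C(=O)CC(C)=O)c(C)c2OC)cc(C)c1C(=O)OCc1ccccc1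
A10 | alternative 3 | benzyl 4-{[4-[(2,4-dihydroxy-3,6-dimethylbenzoyl)oxy]-2-methoxy-3,5,6-trimethylbenzoyl]oxy}-2-methoxy-3,6-dimethylbenzoate | COc1c(C)c(OC(=O)c2c(C)c(C)c(OC(=O)c3c(C)cc(O)c(C)c3O)c(C)c2OC)cc(C)c1C(=O)OCc1ccccc1
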